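The quinone ring (numbering: C1/C4 carbonyls, C2 acetoxy, C5 hydroxy, C3/C6 aryl) is read, as in its presumed biosynthesis, as a head-to-tail dimer of two 4-hydroxyphenylpyruvate (aryl–C3) units: each carbonyl carbon (C1, C4) is the carboxyl carbon of one unit and carries the aryl-bearing carbon (C6, C3) of the other. A phenoxide-triggered Claisen–Dieckmann cyclodimerisation of an enol-masked, acyl-activated arylpyruvate, the 5-arylidene-1,3-dioxolan-4-one 6, should forge C1–C6 and C3–C4 in one operation and give the 2,5-diaryl-3,6-dihydroxyquinone directly at the right oxidation level, losing only acetone. Mono-acetylation of the symmetric core and acidolysis of the two tert-butyl ethers complete the route.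

Key step: step 2

Remark: 2,2-dimethyl-1,3-dioxolan-4-one is taken as purchasable; the dihydroxyquinone 9 is a degenerate tautomer pair whose dianion has four equivalent oxygens, so only one monoacetate constitution can form.

Step 1
Reactants: 1 4-(tert-butoxy)benzaldehyde; 2 2,2-dimethyl-1,3-dioxolan-4-one
Product: 6 (Z)-5-[4-(tert-butoxy)benzylidene]-2,2-dimethyl-1,3-dioxolan-4-one, via lithium enolate 3 (not isolated), via lithium aldolate 4 (not isolated), via mesylate 5 (not isolated)
Conditions: 2 (1.2 equiv), LiN(SiMe3)2 (1.2 equiv), THF, −78 °C; 1, −78 °C; MsCl (1.5 equiv), −78 → 0 °C; DBU (3 equiv), 0 °C → rt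
Reagents that add atoms: none
Why: Telescoped aldol condensation: the lithium enolate 3 of the glycolate acetonide adds to the non-enolisable aldehyde, the aldolate 4 is O-mesylated and DBU effects E1cB elimination of 5 to the conjugated alkene, expected as the thermodynamically preferred Z isomer (aryl anti to the lactone carbonyl), a geometry that is in any case erased in step 2.

Step 2
Reactants: 6 (two molecules)
Product: 9 2,5-bis[4-(tert-butoxy)phenyl]-3,6-dihydroxycyclohexa-2,5-diene-1,4-dione, via sodium enolate 7 (not isolated), via open-chain dienolate 8 (not isolated)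
Conditions: NaOPh (anhydrous, 1.1 equiv per 6, added over 3 h), THF, 25 °C, then 55 °C; then 1 M HCl
Reagents that add atoms: none
Why: Proposed new method: phenoxide adds to the lactone carbonyl of 6 and the ring collapses with loss of acetone to the phenyl arylpyruvate enolate 7, whose benzylic carbon is acylated by a second molecule of 6 (again with loss of acetone) to give, after deprotonation, the dienolate 8, which closes by Dieckmann attack of its terminal enolate carbon on the phenyl ester and expels phenoxide, and tautomerisation gives the dihydroxyquinone without any redox step. The closest known reaction types are the alkoxide opening of 5-ylidene-1,3-dioxolan-4-ones to 2-oxo ester enolates, the C-acylation of ester enolates by the same dioxolanones, the Claisen–Dieckmann cyclodimerisation of succinate esters to succinylsuccinates and the methoxide-induced closure of ring-opened pyrandione lactones to terphenylquinones, and the biosynthetic model is the thioester-mediated dimerisation of 4-hydroxyphenylpyruvate. The one ring closes in a 6-exo-trig (enolexo) Dieckmann mode, and no stereocentre is created. The step needs C- over O-acylation and Claisen over aldol reactivity: O-acylated enols (including a pyrandione lactone) are active esters that phenoxide and enolates reopen, whereas each C-acylation is locked by formation of a stabilised enolate and finally of the quinone dianion, so the system should funnel to 9. Aldol diversion is suppressed because in 6 the ketone is masked as an enol ketal and, under aprotic conditions with one equivalent of base per unit, every liberated ketone exists only as its enolate (phenol is too weak an acid to reprotonate it), leaving ester-type carbonyls as the sole electrophiles. Head-to-tail regiochemistry is inherent in the monomer (one nucleophilic benzylic carbon, one acylating carbon), and slow addition of NaOPh keeps neutral 6 in excess over 7 so that the first C–C bond forms between an anion and a neutral acyl donor.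

Step 3
Reactants: 9
Product: 11 2,5-bis[4-(tert-butoxy)phenyl]-4-hydroxy-3,6-dioxocyclohexa-1,4-dien-1-yl acetate, via disodium salt 10 (not isolated)
Conditions: NaH (2.05 equiv), THF–DMF (4:1), 0 °C; AcCl (1.0 equiv, slow addition), −60 → −20 °C; cold 0.5 M HCl
Reagents that add atoms: acetyl chloride CC(=O)Cl
Why: O-acylation of an enolate (vinylogous carboxylate) by an acid chloride, in which the dianion 10 should be far more nucleophilic than the monoanion of the product, whose remaining oxygen is deactivated by the new vinylogous anhydride, so that one acetyl group is transferred.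

Step 4
Reactants: 11
Product: 12 4-hydroxy-2,5-bis(4-hydroxyphenyl)-3,6-dioxocyclohexa-1,4-dien-1-yl acetate (2-O-acetylatromentin, the target)
Conditions: CF3CO2H–CH2Cl2 (1:2), 0 °C → rt, N2 sweep; evaporation, trituration
Reagents that add atoms: none
Why: Acidolysis of aryl tert-butyl ethers (E1 loss of the tert-butyl cation as isobutene) needs neither nucleophile nor base and should therefore spare the enol acetate and the quinone.

Compound list
1 | 4-(tert-butoxy)benzaldehyde | CC(C)(C)Oc1ccc(C=O)cc1 | starting material
2 | 2,2-dimethyl-1,3-dioxolan-4-one | CC1(C)OCC(=O)O1 | starting material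
3 | lithium enolate of 2 (lithium 2,2-dimethyl-1,3-dioxol-4-olate) | [Li+].CC1(C)OC=C([O-])O1 | intermediate
4 | lithium [4-(tert-butoxy)phenyl](2,2-dimethyl-5-oxo-1,3-dioxolan-4-yl)methanolate, racemic mixture of diastereomers | [Li+].CC(C)(C)Oc1ccc(C([O-])C2OC(C)(C)OC2=O)cc1 | intermediate
5 | [4-(tert-butoxy)phenyl](2,2-dimethyl-5-oxo-1,3-dioxolan-4-yl)methyl methanesulfonate, racemic mixture of diastereomers | CC(C)(C)Oc1ccc(C(OS(C)(=O)=O)C2OC(C)(C)OC2=O)cc1 | intermediate
6 | (Z)-5-[4-(tert-butoxy)benzylidene]-2,2-dimethyl-1,3-dioxolan-4-one | CC(C)(C)Oc1ccc(/C=C2\OC(C)(C)OC2=O)cc1 | intermediate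
7 | sodium (Z)-1-[4-(tert-butoxy)phenyl]-3-oxo-3-phenoxyprop-1-en-2-olate (enolate of the phenyl arylpyruvate) | [Na+].CC(C)(C)Oc1ccc(/C=C(\[O-])C(=O)Oc2ccccc2)cc1 | intermediate
8 | disodium dienolate of phenyl 3,6-bis[4-(tert-butoxy)phenyl]-2,4,5-trioxohexanoate (delocalised, alkene geometry not fixed) | [Na+].[Na+].CC(C)(C)Oc1ccc(C=C([O-])C([O-])=C(C(=O)C(=O)Oc2ccccc2)c2ccc(OC(C)(C)C)cc2)cc1 | intermediate
9 | 2,5-bis[4-(tert-butoxy)phenyl]-3,6-dihydroxycyclohexa-2,5-diene-1,4-dione | CC(C)(C)Oc1ccc(C2=C(O)C(=O)C(c3ccc(OC(C)(C)C)cc3)=C(O)C2=O)cc1 | intermediate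
10 | disodium salt of 9 | [Na+].[Na+].CC(C)(C)Oc1ccc(C2=C([O-])C(=O)C(c3ccc(OC(C)(C)C)cc3)=C([O-])C2=O)cc1 | intermediate
11 | 2,5-bis[4-(tert-butoxy)phenyl]-4-hydroxy-3,6-dioxocyclohexa-1,4-dien-1-yl acetate | CC(=O)OC1=C(c2ccc(OC(C)(C)C)cc2)C(=O)C(O)=C(c2ccc(OC(C)(C)C)cc2)C1=O | intermediate
12 | 4-hydroxy-2,5-bis(4-hydroxyphenyl)-3,6-dioxocyclohexa-1,4-dien-1-yl acetate | CC(=O)OC1=C(c2ccc(O)cc2)C(=O)C(O)=C(c2ccc(O)cc2)C1=O | target

Total step count: 4. Longest linear sequence: 4 steps (1 → 6 → 9 → 11 → 12).

Steps most likely to fail

Step 2 (the proposed new method). The first intermolecular acylation may stall at reversibly O-acylated material. Alternatively, traces of protonated keto form may divert the enolates into aldol-type dimerisation (butenolide or five-membered carbocycle formation) faster than the Claisen pathway. The fallback makes the two bonds one after the other with known reactions, setting out from 6 and returning at 9. Methanolysis of 6 (NaOMe cat., MeOH, 0 °C) should give methyl (Z)-3-[4-(tert-butoxy)phenyl]-2-hydroxyprop-2-enoate F1. Deprotonation (LiN(SiMe3)2, THF, −78 °C) would give its lithium enolate F2, which is C-acylated by a second equivalent of 6 (−78 → 0 °C, the known acylation of lithium ester enolates by 5-arylidene-1,3-dioxolan-4-ones). Acidification would give methyl 3,6-bis[4-(tert-butoxy)phenyl]-2,4,5-trioxohexanoate F3, taken on crude. Dieckmann closure of F3 (NaOMe, MeOH, reflux, then 1 M HCl) would then deliver 9.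

Step 3. Over-acylation and acetyl scrambling between quinone oxygens may erode the mono-selectivity towards a statistical mixture of 9, monoacetate and diacetate. The fallback sets out from 9 and returns at 11. Exhaustive acetylation (Ac2O, pyridine, DMAP cat., CH2Cl2, 0 °C) would give 2,5-bis[4-(tert-butoxy)phenyl]-3,6-dioxocyclohexa-1,4-diene-1,4-diyl diacetate F4. Transesterification with exactly one equivalent of NaOMe (THF–MeOH, −40 °C, then cold 0.5 M HCl) should remove a single acetyl group, because the first cleavage leaves an anionic, electron-rich monoacetate that resists further attack.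

Step 1. Self-condensation of the lactone enolate before aldol addition, or incomplete mesylation and elimination in the one-pot sequence, may lower the throughput. The fallback is a Wittig olefination that sets out from 2 and returns at 6. Radical bromination of 2 (NBS, AIBN cat., PhCF3, 80 °C) would give racemic 5-bromo-2,2-dimethyl-1,3-dioxolan-4-one F5. Treatment with PPh3 (toluene, rt) would give (2,2-dimethyl-5-oxo-1,3-dioxolan-4-yl)triphenylphosphonium bromide F6. Et3N would convert F6 into the stabilised ylide 2,2-dimethyl-5-(triphenyl-λ5-phosphanylidene)-1,3-dioxolan-4-one F7, which on heating with aldehyde 1 (toluene, 80 °C) should give 6.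

Further compounds
F1 | step 2 | methyl (Z)-3-[4-(tert-butoxy)phenyl]-2-hydroxyprop-2-enoate | CC(C)(C)Oc1ccc(/C=C(\O)C(=O)OC)cc1
F2 | step 2 | lithium enolate of F1 | [Li+].CC(C)(C)Oc1ccc(/C=C(\[O-])C(=O)OC)cc1
F3 | step 2 | methyl 3,6-bis[4-(tert-butoxy)phenyl]-2,4,5-trioxohexanoate (racemic, enolisable centre; drawn as the keto form) | COC(=O)C(=O)C(c1ccc(OC(C)(C)C)cc1)C(=O)C(=O)Cc1ccc(OC(C)(C)C)cc1
F4 | step 3 | 2,5-bis[4-(tert-butoxy)phenyl]-3,6-dioxocyclohexa-1,4-diene-1,4-diyl diacetate | CC(=O)OC1=C(c2ccc(OC(C)(C)C)cc2)C(=O)C(OC(C)=O)=C(c2ccc(OC(C)(C)C)cc2)C1=O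
F5 | step 1 | 5-bromo-2,2-dimethyl-1,3-dioxolan-4-one (racemic) | CC1(C)OC(Br)C(=O)O1
F6 | step 1 | (2,2-dimethyl-5-oxo-1,3-dioxolan-4-yl)triphenylphosphonium bromide (racemic) | CC1(C)OC([P+](c2ccccc2)(c2ccccc2)c2ccccc2)C(=O)O1.[Br-]
F7 | step 1 | 2,2-dimethyl-5-(triphenyl-λ5-phosphanylidene)-1,3-dioxolan-4-one | CC1(C)OC(=P(c2ccccc2)(c2ccccc2)c2ccccc2)C(=O)O1
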